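The earlier runs and the new flask are simulated for substances that don't exist, noise included.

4 questions stood on this flask, and I wanted its peak and closing time by hand, by counting turnovers.

| flask | starting material | remark | time |
|---|---|---|---|
| Thursday's | 0.034 M | run made earlier |  |
| Tuesday's | 0.075 M | run made earlier |  |
| flask | 0.050 M |  | 2.5 h |

- Thursday's (time / min: single ring / %, starting material / %): 0.833: 23, 13; 4.00: 29, 0; 20.0: 22, 0; 90.0: 5, 4
- Tuesday's (time / min: single ring / %, starting material / %): 0.833: 15, 5; 4.00: 12, 2; 20.0: 14, 1; 90.0: 1, 0

(standard deviation of a reading: 2 percentage points)

- the numbers in the tables scatter by 2 percentage points (one standard deviation)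
- a reading or a percentage of single ring counts all its forms, free or not

- time up to 2.5 h at which single ring stands highest, in min
- the amount of single ring, in percent of the starting material charged, at that time
- earliest time at which at least nineteen twentieths of that best amount are there, in min
- latest time at which they still are

One turnover of a species is one lifetime, 1/k. In Thursday's run, single ring read 22% at 20.0 min, with starting material at 0%, and 5% at 90.0 min, so I read a loss constant k = 0.0212 min⁻¹. That reading is soft, since each value scatters by 2 percentage points. Taken over to this flask, the turnover count n = k·t reached 3.17 at 2.5 h.

Thursday's reading of 13% of starting material at 0.833 min gave it a constant K = 2.45 min⁻¹, which I let stand in for this flask, although this flask was charged with 0.050 M against Thursday's 0.034 M. Assuming that a fixed share of the starting material used became single ring, I put the peak where making equalled loss, with starting material at k/K = 0.864%, which came at 1.94 min. Losing a twentieth takes 0.0513 turnovers, so I closed the window at 0.0727 h.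

The forecast gave a peak of 21% at 2 min, open from 0.7 min and shut at 0.1 h, later than my close, on this ground: “Balancing formation and decay”.

The flask gave 21.6% at 1.99 min, open from 0.964 min and shut at 0.0764 h.

    starting material → single ring (k = 0.0180 s⁻¹)
    2 starting material → open dimer (k = 0.740 L mol⁻¹ s⁻¹)
    starting material + open dimer → open trimer (k = 0.420 L mol⁻¹ s⁻¹)
    open dimer → ring dimer (k = 0.0270 s⁻¹)
    starting material + single ring → side product (k = 0.840 L mol⁻¹ s⁻¹)
    single ring → over-reaction product (k = 4.30 × 10⁻⁴ s⁻¹)
    crystals ⇌ single ring, rate k7*(cs7 - [single ring]) while solid is left; crystals form when [single ring] > cs7 (solubility = 27.0 mM, k = 0.540 s⁻¹)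

At that peak this flask held 1.04% of starting material, beside my 0.864%. Counting 3.17 turnovers down from 21.6% gives 0.907% at 2.50 h, and the flask held 0.482%.

In the neighbour charged with 0.020 M, the same count from its best of 38.0% of single ring gives 1.60% at 2.50 h. The computed amount of single ring there was 0.860%.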